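**Retrosynthetic overview**

1. Locants (stilbenoid numbering): C7a = O-CH(Ar) and C8a = the adjacent CH of the dihydrofuran. C7b = CH(Ar) and C8b = CH2 of the seven-membered ring. Ring A is the resorcinol ring (C9a bears C8a, C10a bears C7b, C11a bears OH). Ring B is the benzene ring of the benzofuran (C9b bears C8b, C10b bears C8a, C11b bears the ring O).
2. Endgame: debenzylation comes last. Before it, the O-C7a bond is closed by acid-equilibrated cyclisation of a 5-benzylidene-dibenzosuberane phenol, whose C7a-C8a bond comes from a benzyl Grignard reagent and a diaryl ketone (C8a as C=O).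
3. Key disconnection: C8b-C9b and C8a-C10b are cut together. This leads back to 3,5-bis(benzyloxy)benzyne, which inserts into the bond between C-1 and C-2 of a 3-aryl-2-sulfonylindan-1-one. The five-membered ring is temporary and the sulfone is a removable activator.
4. Enabling feature: C9b and C10b are ortho neighbours of ring B, and C10b is flanked by the O-bearing C11b. The aryne C9b≡C10b is therefore polarised to take a carbanion at C9b and to deliver its aryl anion (C10b) to an acyl carbon. The arc C8b-C7b-C10a-C9a-C8a folds into an indanone once C8b and C8a are joined.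
5. Stereochemistry and ring order: C7b is set by Rh catalysis, and C8a and C7a are relayed from it in one event. Rings form in the order temporary cyclopentanone, then seven-membered ring (by ring expansion), then dihydrofuran.

Key step: step 7

Assumption: the sense of induction of the chiral diene in step 3 is taken over from simpler β-aryl vinyl sulfones. If this substrate responds in the opposite sense, the antipodal ligand is used.

**Step 1**
Reactants: 1 methyl 3,5-bis(benzyloxy)benzoate
Product: 2 methyl 3,5-bis(benzyloxy)-2-bromobenzoate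
Conditions: NBS (1.0 equiv), MeCN, 0 °C to rt, dark
Reagents that add atoms: N-bromosuccinimide O=C1CCC(=O)N1Br
Why: Electrophilic aromatic bromination should go to C-2, which is ortho to one and para to the other benzyloxy group and less crowded than C-4 between the two ethers, as is usual for 3,5-dialkoxybenzoates.

**Step 2**
Reactants: 2 methyl 3,5-bis(benzyloxy)-2-bromobenzoate, 3 phenyl vinyl sulfone
Product: 4 methyl 3,5-bis(benzyloxy)-2-[(E)-2-(phenylsulfonyl)ethenyl]benzoate
Conditions: Pd2(dba)3 (2 mol %), P(t-Bu)3·HBF4 (8 mol %), Cy2NMe (1.5 equiv), dioxane, 100 °C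
Reagents that add atoms: none
Why: In this Mizoroki-Heck reaction the bulky electron-rich phosphine allows oxidative addition to the doubly ortho-substituted bromide, and the terminal acceptor alkene gives the E β-aryl vinyl sulfone.

**Step 3**
Reactants: 4 methyl 3,5-bis(benzyloxy)-2-[(E)-2-(phenylsulfonyl)ethenyl]benzoate, 5 4-(benzyloxy)phenylboronic acid
Product: 6 methyl 3,5-bis(benzyloxy)-2-[(1S)-1-[4-(benzyloxy)phenyl]-2-(phenylsulfonyl)ethyl]benzoate
Conditions: [RhCl(C2H4)2]2 (2.5 mol %), chiral bicyclic diene ligand (Ph-bod* or tfb* type, 5.5 mol %), aq KOH (20 mol %), 5 (2.5 equiv), dioxane, 60 °C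
Reagents that add atoms: none
Why: This is a Hayashi-Miyaura asymmetric conjugate addition to a β-aryl vinyl phenyl sulfone, for which chiral diene-rhodium catalysts are known to be active and to suppress cine substitution, and the ligand-controlled face of aryl-rhodium insertion sets C7b as S.

**Step 4**
Reactants: 6 methyl 3,5-bis(benzyloxy)-2-[(1S)-1-[4-(benzyloxy)phenyl]-2-(phenylsulfonyl)ethyl]benzoate
Product: 7 (2R,3S)-4,6-bis(benzyloxy)-3-[4-(benzyloxy)phenyl]-2-(phenylsulfonyl)-2,3-dihydro-1H-inden-1-one
Conditions: LDA (2.2 equiv), THF, -78 to 0 °C; aq NH4Cl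
Reagents that add atoms: none
Why: A Dieckmann-type 5-exo-trig acylation of the α-sulfonyl carbanion by the neighbouring methyl ester is driven by deprotonation of the β-ketosulfone formed, the labile C-2 settles trans to the aryl group by equilibration, and C-3 is not touched.

**Step 5**
Reactants: 8 3,5-bis(benzyloxy)phenol
Product: 9 3,5-bis(benzyloxy)-2-bromophenol
Conditions: NBS (1.0 equiv), i-Pr2NH (10 mol %), CH2Cl2, -78 to 0 °C
Reagents that add atoms: N-bromosuccinimide O=C1CCC(=O)N1Br
Why: Amine-catalysed ortho-selective electrophilic bromination of a phenol should prefer C-2 over C-4, because C-4 lies between two bulky benzyloxy groups and C-2 is also favoured statistically.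

**Step 6**
Reactants: 9 3,5-bis(benzyloxy)-2-bromophenol
Product: 12 3,5-bis(benzyloxy)-2-(trimethylsilyl)phenyl trifluoromethanesulfonate, via aryl silyl ether 10 (not isolated), via lithium silylphenoxide 11 (not isolated)
Conditions: HMDS, THF, 65 °C, concentrate; n-BuLi (1.1 equiv), THF, -78 °C; Tf2O (1.2 equiv), -78 °C to rt
Reagents that add atoms: hexamethyldisilazane C[Si](C)(C)N[Si](C)(C)C; triflic anhydride O=S(=O)(OS(=O)(=O)C(F)(F)F)C(F)(F)F
Why: O-silylation, bromine-lithium exchange, retro-Brook 1,3-O-to-C silyl shift and O-triflation form the standard sequence to o-silylaryl triflate aryne precursors, and benzyl ethers tolerate it at -78 °C.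

**Step 7**
Reactants: 7 (2R,3S)-4,6-bis(benzyloxy)-3-[4-(benzyloxy)phenyl]-2-(phenylsulfonyl)-2,3-dihydro-1H-inden-1-one, 12 3,5-bis(benzyloxy)-2-(trimethylsilyl)phenyl trifluoromethanesulfonate
Product: 15 (11S)-1,3,6,8-tetrakis(benzyloxy)-11-[4-(benzyloxy)phenyl]-10-(phenylsulfonyl)-10,11-dihydro-5H-dibenzo[a,d][7]annulen-5-one (C-10 epimers), via aryne 13 (not isolated), via caesium benzocyclobutenoxide 14 (not isolated)
Conditions: CsF (3 equiv), MeCN, 60 °C, 12 (1.2 equiv) added slowly
Reagents that add atoms: none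
Why: Fluoride-induced 1,2-elimination of 12 releases aryne 13, the caesium enolate of 7 adds to it through C-2, the aryl anion closes onto the indanone C=O to give 14, and retro-aldol-type fragmentation of the strained bond between C-1 and C-2 expels the sulfonyl-stabilised carbanion, so the aryne ends up inserted between these two carbons (aryne acyl-alkylation, a σ-bond insertion with two-carbon ring expansion known for cyclic β-ketoesters and α-sulfonyl cycloalkanones). The seven-membered ring is thus not closed end to end but grows out of the five-membered ring by a 4-exo-trig closure of the aryl anion on the ketone, followed by cleavage of the bond shared by the four- and five-membered rings. The regioselectivity needed (C8b to C9b, acyl C8a to C10b) is secured by the benzyloxy group next to the triple bond, whose inductive pull and the resulting aryne distortion direct the carbanion to the distal carbon and place the aryl anion ortho to oxygen. Insertion should win over plain arylation because the arylated carbon is quaternary, offers no proton, and holds the aryl anion 1,4 to a non-enolisable ketone that the two meta benzyloxy groups of ring A do not deactivate. The only new stereocentre, C-10 (C8b), arises by protonation as an inconsequential epimer mixture and is erased in step 8. C-11 (C7b) stays a spectator because the medium is buffered first by acidic 7 and then by the C-10 proton of 15, whose anion cannot expel sulfinate.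

**Step 8**
Reactants: 15 (11S)-1,3,6,8-tetrakis(benzyloxy)-11-[4-(benzyloxy)phenyl]-10-(phenylsulfonyl)-10,11-dihydro-5H-dibenzo[a,d][7]annulen-5-one
Product: 16 (11S)-1,3,6,8-tetrakis(benzyloxy)-11-[4-(benzyloxy)phenyl]-10,11-dihydro-5H-dibenzo[a,d][7]annulen-5-one
Conditions: SmI2 (2.5 equiv), THF-MeOH, -78 °C
Reagents that add atoms: none
Why: In this reductive desulfonylation by single-electron transfer the diaryl ketyl expels the ortho-benzylic sulfinate (vinylogous to the familiar SmI2 cleavage of α-sulfonyl ketones), a second electron and MeOH deliver the CH2 group, and limited reagent at low temperature should spare the ketone and C-11.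

**Step 9**
Reactants: 16 (11S)-1,3,6,8-tetrakis(benzyloxy)-11-[4-(benzyloxy)phenyl]-10,11-dihydro-5H-dibenzo[a,d][7]annulen-5-one
Product: 17 (11S)-1,3,8-tris(benzyloxy)-11-[4-(benzyloxy)phenyl]-6-hydroxy-10,11-dihydro-5H-dibenzo[a,d][7]annulen-5-one
Conditions: MgBr2·OEt2 (3 equiv), toluene-Et2O, 70 °C; 1 M HCl
Reagents that add atoms: none
Why: In this chelation-controlled ether cleavage Mg(II) bridges the ketone oxygen and the only benzyloxy group ortho to it (C-6), so bromide removes just this benzyl group, a known selective debenzylation of ortho-acyl aryl benzyl ethers.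

**Step 10**
Reactants: 17 (11S)-1,3,8-tris(benzyloxy)-11-[4-(benzyloxy)phenyl]-6-hydroxy-10,11-dihydro-5H-dibenzo[a,d][7]annulen-5-one, 18 4-(benzyloxy)benzyl chloride
Product: 20 (11S)-1,3,8-tris(benzyloxy)-5-[4-(benzyloxy)benzyl]-11-[4-(benzyloxy)phenyl]-10,11-dihydro-5H-dibenzo[a,d][7]annulene-5,6-diol (C-5 epimers), via benzylmagnesium chloride 19 (not isolated)
Conditions: 18, Mg, THF, 0 °C (slow addition); then 17 (0.25 equiv relative to 19), LaCl3·2LiCl (1 equiv), THF, 0 °C to rt; aq NH4Cl
Reagents that add atoms: none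
Why: This is a Grignard 1,2-addition to a dibenzosuberone-type ketone without α-hydrogen, in which the lanthanum salt raises the electrophilicity of the phenoxide-bound carbonyl and damps basicity, and the new carbinol centre needs no control because it becomes sp2 in step 11.

**Step 11**
Reactants: 20 (11S)-1,3,8-tris(benzyloxy)-5-[4-(benzyloxy)benzyl]-11-[4-(benzyloxy)phenyl]-10,11-dihydro-5H-dibenzo[a,d][7]annulene-5,6-diol
Product: 22 penta-O-benzylampelopsin B (7aS,8aS,7bS), via benzylidene phenol 21 (not isolated)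
Conditions: p-TsOH·H2O (0.3 equiv), 1,2-dichloroethane, 60 °C, until the isomer composition no longer changes
Reagents that add atoms: none
Why: Acid-catalysed dehydration to 21 is followed by intramolecular hydroalkoxylation (reversible protonation at C8a gives the 4-benzyloxybenzyl cation at C7a, which the C11b phenol traps in a five-membered closure), and since every step is reversible C8a and C7a are set together under thermodynamic substrate control from C7b: the 2,3-trans dihydrofuran is favoured, and the ring fusion forces the hydrogen at C8a pseudo-axial and C7a pseudo-equatorial on the boat-shaped seven-membered ring, which only in the (7aS,8aS) isomer lets the C7b aryl group stay pseudo-axial and clear of the peri C11a benzyloxy group.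

**Step 12**
Reactants: 22 penta-O-benzylampelopsin B
Product: 23 ampelopsin B (7aS,8aS,7bS)
Conditions: H2 (1 atm), 10 % Pd/C, EtOAc-MeOH, rt
Reagents that add atoms: none
Why: Catalytic hydrogenolysis should cleave the five primary benzyl aryl ethers much faster than the hindered secondary cyclic C7a-O bond, a chemoselectivity known for benzyl-protected dihydrobenzofuran stilbenoids, and no stereocentre is touched.

**Compound list**

1 | methyl 3,5-bis(benzyloxy)benzoate | COC(=O)c1cc(OCc2ccccc2)cc(OCc2ccccc2)c1 | starting material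
2 | methyl 3,5-bis(benzyloxy)-2-bromobenzoate | COC(=O)c1cc(OCc2ccccc2)cc(OCc2ccccc2)c1Br | intermediate
3 | phenyl vinyl sulfone | C=CS(=O)(=O)c1ccccc1 | starting material
4 | methyl 3,5-bis(benzyloxy)-2-[(E)-2-(phenylsulfonyl)ethenyl]benzoate | COC(=O)c1cc(OCc2ccccc2)cc(OCc2ccccc2)c1/C=C/S(=O)(=O)c1ccccc1 | intermediate
5 | 4-(benzyloxy)phenylboronic acid | OB(O)c1ccc(OCc2ccccc2)cc1 | starting material
6 | methyl 3,5-bis(benzyloxy)-2-[(1S)-1-[4-(benzyloxy)phenyl]-2-(phenylsulfonyl)ethyl]benzoate | O(Cc1ccccc1)c1ccc(cc1)[C@@H](c1c(C(=O)OC)cc(OCc2ccccc2)cc1OCc1ccccc1)CS(=O)(=O)c1ccccc1 | intermediate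
7 | (2R,3S)-4,6-bis(benzyloxy)-3-[4-(benzyloxy)phenyl]-2-(phenylsulfonyl)-2,3-dihydro-1H-inden-1-one | O(Cc1ccccc1)c1ccc(cc1)[C@H]1c2c(OCc3ccccc3)cc(OCc3ccccc3)cc2C(=O)[C@@H]1S(=O)(=O)c1ccccc1 | intermediate
8 | 3,5-bis(benzyloxy)phenol | Oc1cc(OCc2ccccc2)cc(OCc2ccccc2)c1 | starting material
9 | 3,5-bis(benzyloxy)-2-bromophenol | Oc1cc(OCc2ccccc2)cc(OCc2ccccc2)c1Br | intermediate
10 | [3,5-bis(benzyloxy)-2-bromophenoxy]trimethylsilane | C[Si](C)(C)Oc1cc(OCc2ccccc2)cc(OCc2ccccc2)c1Br | intermediate
11 | lithium 3,5-bis(benzyloxy)-2-(trimethylsilyl)phenoxide | [Li+].[O-]c1cc(OCc2ccccc2)cc(OCc2ccccc2)c1[Si](C)(C)C | intermediate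
12 | 3,5-bis(benzyloxy)-2-(trimethylsilyl)phenyl trifluoromethanesulfonate | C[Si](C)(C)c1c(OCc2ccccc2)cc(OCc2ccccc2)cc1OS(=O)(=O)C(F)(F)F | intermediate
13 | 3,5-bis(benzyloxy)benzyne | C1#CC(OCc2ccccc2)=CC(OCc2ccccc2)=C1 | intermediate
14 | caesium benzocyclobutenoxide (aryne bridging C-1 and C-2 of 7 on the face anti to the 3-aryl group) | O(Cc1ccccc1)c1ccc(cc1)[C@H]1c2c(OCc3ccccc3)cc(OCc3ccccc3)cc2[C@]4([O-])c5c(OCc3ccccc3)cc(OCc3ccccc3)cc5[C@]14S(=O)(=O)c1ccccc1.[Cs+] | intermediate
15 | (11S)-1,3,6,8-tetrakis(benzyloxy)-11-[4-(benzyloxy)phenyl]-10-(phenylsulfonyl)-10,11-dihydro-5H-dibenzo[a,d][7]annulen-5-one (C-10 epimers) | O(Cc1ccccc1)c1ccc(cc1)[C@H]1c2c(OCc3ccccc3)cc(OCc3ccccc3)cc2C(=O)c2c(OCc3ccccc3)cc(OCc3ccccc3)cc2C1S(=O)(=O)c1ccccc1 | intermediate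
16 | (11S)-1,3,6,8-tetrakis(benzyloxy)-11-[4-(benzyloxy)phenyl]-10,11-dihydro-5H-dibenzo[a,d][7]annulen-5-one | O(Cc1ccccc1)c1ccc(cc1)[C@H]1c2c(OCc3ccccc3)cc(OCc3ccccc3)cc2C(=O)c2c(OCc3ccccc3)cc(OCc3ccccc3)cc2C1 | intermediate
17 | (11S)-1,3,8-tris(benzyloxy)-11-[4-(benzyloxy)phenyl]-6-hydroxy-10,11-dihydro-5H-dibenzo[a,d][7]annulen-5-one | O(Cc1ccccc1)c1ccc(cc1)[C@H]1c2c(OCc3ccccc3)cc(OCc3ccccc3)cc2C(=O)c2c(O)cc(OCc3ccccc3)cc2C1 | intermediate
18 | 4-(benzyloxy)benzyl chloride | ClCc1ccc(OCc2ccccc2)cc1 | starting material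
19 | 4-(benzyloxy)benzylmagnesium chloride | Cl[Mg]Cc1ccc(OCc2ccccc2)cc1 | intermediate
20 | (11S)-1,3,8-tris(benzyloxy)-5-[4-(benzyloxy)benzyl]-11-[4-(benzyloxy)phenyl]-10,11-dihydro-5H-dibenzo[a,d][7]annulene-5,6-diol (C-5 epimers) | O(Cc1ccccc1)c1ccc(cc1)[C@H]1c2c(OCc3ccccc3)cc(OCc3ccccc3)cc2C(O)(Cc2ccc(OCc3ccccc3)cc2)c2c(O)cc(OCc3ccccc3)cc2C1 | intermediate
21 | (11S)-1,3,8-tris(benzyloxy)-5-[4-(benzyloxy)benzylidene]-11-[4-(benzyloxy)phenyl]-10,11-dihydro-5H-dibenzo[a,d][7]annulen-6-ol (E/Z mixture) | O(Cc1ccccc1)c1ccc(cc1)[C@H]1c2c(OCc3ccccc3)cc(OCc3ccccc3)cc2C(=Cc2ccc(OCc3ccccc3)cc2)c2c(O)cc(OCc3ccccc3)cc2C1 | intermediate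
22 | penta-O-benzylampelopsin B (7aS,8aS,7bS) | C(c1ccccc1)Oc1ccc([C@@H]2Cc3cc(OCc5ccccc5)cc4c3[C@H](c3cc(OCc5ccccc5)cc(OCc5ccccc5)c32)[C@@H](c2ccc(OCc5ccccc5)cc2)O4)cc1 | intermediate
23 | ampelopsin B (7aS,8aS,7bS) | Oc1ccc([C@@H]2Cc3cc(O)cc4c3[C@H](c3cc(O)cc(O)c32)[C@@H](c2ccc(O)cc2)O4)cc1 | target

**Step count**

Total step count: 12. Longest linear sequence: 10 (steps 1-4 and 7-12).

**Steps most likely to fail**

Step 7. The hindered enolate may be O-arylated. The aryl anion may also be quenched before the four-membered ring closes, so that the reaction stops at plain arylation without ring expansion. Prolonged exposure to base may further cause loss of sulfinate from the product and thereby loss of the C7b stereocentre.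

The fallback makes the two bonds one after the other with known reactions and sets out from 7. Metal-free α-arylation with [3,5-bis(benzyloxy)phenyl](mesityl)iodonium triflate and t-BuOK should give the 2-aryl-2-sulfonylindanone F1. KOH in aqueous dioxane should open this non-enolisable β-ketosulfone by retro-Claisen cleavage to the sulfonyl acid F2. Sodium amalgam in buffered MeOH should remove the sulfone to give the triarylethane acid F3. TFAA in CH2Cl2 should then close the seven-membered ring by intramolecular Friedel-Crafts acylation at either of the two equivalent, doubly activated positions of the 3,5-bis(benzyloxy)phenyl ring. The route is rejoined at 16.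

Step 11. Equilibration may be incomplete, or the energy gap between the diastereomeric ring-fused products may be too small. Either case amounts to poor facial selectivity in the protonation at C8a. Acid-induced migration or loss of benzyl groups may also compete.

The fallback replaces proton delivery by kinetically controlled carbon-carbon bond formation anti to the C7b aryl group and sets out from 17. NaBH4 should give the hydroxybenzhydrol F4. Sodium benzenesulfinate in aqueous formic acid should convert it into the 5-sulfonyl phenol F5. Separately, 18 and tetrahydrothiophene should give the sulfonium salt F6. Cs2CO3 in MeCN should then release the ortho-quinone methide F7 from F5 and the ylide from F6. Their formal [4+1] annulation proceeds by ylide attack on C8a from the face opposite the pseudo-axial aryl group, followed by SN2 closure of the phenoxide to the trans dihydrofuran. This comes back to the route at 22.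

Step 3. Insertion of aryl-rhodium into the doubly ortho-substituted styrenyl sulfone may be slow. Protodeboronation, cine substitution or erosion of enantioselectivity could then take over.

The fallback forms the other aryl-C7b bond (C10a-C7b) intramolecularly and sets out from 2. Acylation of lithiated methyl phenyl sulfone by ester 2 should give the bromoaryl β-ketosulfone F8. Knoevenagel condensation with 4-(benzyloxy)benzaldehyde (piperidine, AcOH, toluene, reflux) should give the α-sulfonyl chalcone F9. A Pd-catalysed asymmetric intramolecular reductive Heck cyclisation (chiral bisphosphine, sodium formate), known for 2'-halochalcones, should close the indanone and set C-3. The route is rejoined at 7.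

**Further compounds**

F1 | step 7 | (2R,3S)-4,6-bis(benzyloxy)-2-[3,5-bis(benzyloxy)phenyl]-3-[4-(benzyloxy)phenyl]-2-(phenylsulfonyl)-2,3-dihydro-1H-inden-1-one (new aryl group anti to the 3-aryl group) | O(Cc1ccccc1)c1ccc(cc1)[C@H]1c2c(OCc3ccccc3)cc(OCc3ccccc3)cc2C(=O)[C@@]1(c1cc(OCc3ccccc3)cc(OCc3ccccc3)c1)S(=O)(=O)c1ccccc1
F2 | step 7 | 3,5-bis(benzyloxy)-2-[(1S)-1-[4-(benzyloxy)phenyl]-2-[3,5-bis(benzyloxy)phenyl]-2-(phenylsulfonyl)ethyl]benzoic acid (C-2 epimers) | O(Cc1ccccc1)c1ccc(cc1)[C@@H](c1c(C(=O)O)cc(OCc2ccccc2)cc1OCc1ccccc1)C(c1cc(OCc2ccccc2)cc(OCc2ccccc2)c1)S(=O)(=O)c1ccccc1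
F3 | step 7 | 3,5-bis(benzyloxy)-2-[(1S)-1-[4-(benzyloxy)phenyl]-2-[3,5-bis(benzyloxy)phenyl]ethyl]benzoic acid | O(Cc1ccccc1)c1ccc(cc1)[C@@H](c1c(C(=O)O)cc(OCc2ccccc2)cc1OCc1ccccc1)Cc1cc(OCc2ccccc2)cc(OCc2ccccc2)c1
F4 | step 11 | (11S)-1,3,8-tris(benzyloxy)-11-[4-(benzyloxy)phenyl]-10,11-dihydro-5H-dibenzo[a,d][7]annulene-5,6-diol (C-5 epimers) | O(Cc1ccccc1)c1ccc(cc1)[C@H]1c2c(OCc3ccccc3)cc(OCc3ccccc3)cc2C(O)c2c(O)cc(OCc3ccccc3)cc2C1
F5 | step 11 | (11S)-1,3,8-tris(benzyloxy)-11-[4-(benzyloxy)phenyl]-5-(phenylsulfonyl)-10,11-dihydro-5H-dibenzo[a,d][7]annulen-6-ol (C-5 epimers) | O(Cc1ccccc1)c1ccc(cc1)[C@H]1c2c(OCc3ccccc3)cc(OCc3ccccc3)cc2C(S(=O)(=O)c2ccccc2)c2c(O)cc(OCc3ccccc3)cc2C1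
F6 | step 11 | 1-[4-(benzyloxy)benzyl]tetrahydrothiophenium chloride | C(c1ccc(OCc2ccccc2)cc1)[S+]1CCCC1.[Cl-]
F7 | step 11 | ortho-quinone methide of ring B (C11b=O, C10b=C8a), (11S) | O(Cc1ccccc1)c1ccc(cc1)[C@H]1c2c(OCc3ccccc3)cc(OCc3ccccc3)cc2C=C2C(=O)C=C(OCc3ccccc3)C=C2C1
F8 | step 3 | 1-[3,5-bis(benzyloxy)-2-bromophenyl]-2-(phenylsulfonyl)ethan-1-one | O=C(CS(=O)(=O)c1ccccc1)c1cc(OCc2ccccc2)cc(OCc2ccccc2)c1Br
F9 | step 3 | (E)-1-[3,5-bis(benzyloxy)-2-bromophenyl]-3-[4-(benzyloxy)phenyl]-2-(phenylsulfonyl)prop-2-en-1-one | c1ccccc1S(=O)(=O)/C(=C/c1ccc(OCc2ccccc2)cc1)C(=O)c1cc(OCc2ccccc2)cc(OCc2ccccc2)c1Br
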